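Ring B (C6–C11, numbering of the target name) holds its two carbon–halogen bonds on neighbouring atoms, C9 (methyl, bromine) and C8 (chlorine). Both are read as former carbonyl carbons, so the C8–C9 bond is disconnected to a methyl ketone and an aldehyde that hang from the spiro carbon C6 of a finished ring A, which already carries the C2 bromide, the C1 gem-dimethyl group and the C5 methylidene group. One SmI2 reduction joins the two carbonyl carbons, closes ring B and sets C8 and C9 as a cis diol. Its oxygens are then exchanged for halogen by substitution, so no electrophilic halogen meets the methylidene group. The precursor is keto aldehyde 14.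

Key step: step 9

Remark on numbering: atom numbers in the text are those of target 20 (ring A = C1–C6 with C1 = CMe2, C2 = CHBr, C5 = C(=CH2); ring B = C6–C11 with C8 = CHCl, C9 = CBr(CH3)); "C5 face" and "C1 face" name the two faces of ring B by the ring-A carbon that lies on them.

Remark on step 4: the cyclisation is expected to give 5 together with its ring double-bond isomers; the mixture is carried on, because step 6 converts all of them into the single enal 8.

Step 1
Reactants: 1 geranyl acetate
Product: 2 (2E)-5-[(2R)-3,3-dimethyloxiran-2-yl]-3-methylpent-2-en-1-yl acetate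
Conditions: 1,2:4,5-di-O-isopropylidene-β-D-erythro-2,3-hexodiulo-2,6-pyranose (0.3 equiv), KHSO5 (as Oxone, 2KHSO5·KHSO4·K2SO4), K2CO3, Bu4NHSO4, MeCN/CH2(OMe)2, aq. Na2B4O7 buffer, 0 °C
Reagents that add atoms: potassium peroxymonosulfate, OOS(=O)(=O)[O-].[K+]
Why: Shi asymmetric epoxidation, in which the chiral dioxirane from the D-fructose-derived ketone should oxidise only the electron-rich 6,7-alkene (the 2,3-alkene is deactivated by the allylic acetate) and its spiro transition state should deliver oxygen to the face that gives the 6R epoxide.

Step 2
Reactants: 2 (R)-6,7-epoxygeranyl acetate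
Product: 3 (2E,6S)-6-bromo-7-hydroxy-3,7-dimethyloct-2-en-1-yl acetate
Conditions: Li2NiBr4, THF, 0 °C → rt
Reagents that add atoms: dilithium tetrabromonickelate, [Li+].[Li+].[Ni+2].[Br-].[Br-].[Br-].[Br-]
Why: Nucleophilic epoxide opening under near-neutral conditions, in which bromide attacks the less substituted carbon in an SN2 reaction, so that this carbon is inverted to S and the tertiary alcohol remains.

Step 3
Reactants: 3 bromohydrin
Product: 4 (2E,6S)-6-bromo-7-chloro-3,7-dimethyloct-2-en-1-yl acetate
Conditions: SOCl2, 2,6-lutidine, CH2Cl2, −40 → 0 °C
Reagents that add atoms: thionyl chloride, O=S(Cl)Cl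
Why: Deoxychlorination with neighbouring-group participation, in which the tertiary chlorosulfite ionises with help from the anti bromine and chloride opens the bromonium ion at the tertiary carbon, so that the C–Br bond and its S configuration are untouched.

Step 4
Reactants: 4 bromochloride
Product: 5 [(1R,3S)-3-bromo-2,2-dimethyl-6-methylidenecyclohexyl]methyl acetate
Conditions: (CF3)2CHOH (0.01 M), 2,6-di-tert-butyl-4-methylpyridine, rt
Reagents that add atoms: none
Why: Bromonium-initiated cation–olefin cyclisation, in which the tertiary chloride leaves in the ionising, non-nucleophilic solvent with bromine participation, the enantiopure bromonium ion is opened at its tertiary carbon by the 2,3-alkene through a chair transition state and proton loss ends the cascade, the C–Br stereocentre never being broken while high dilution suppresses bromonium transfer between alkenes.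

Step 5
Reactants: 5 bromo-gamma-cyclogeranyl acetate
Product: 6 [(1R,3S)-3-bromo-2,2-dimethyl-6-methylidenecyclohexyl]methanol
Conditions: K2CO3, MeOH, 0 °C → rt
Reagents that add atoms: none
Why: Base-catalysed transesterification removes the acetate, and the alkoxide sits cis to the ring bromide and cannot reach its backside, so no cyclic ether should form.

Step 6
Reactants: 6 bromo-gamma-cyclogeraniol
Product: 8 (5S)-5-bromo-2,6,6-trimethylcyclohex-1-ene-1-carbaldehyde (bromo-beta-cyclocitral), via bromo-gamma-cyclocitral 7 (not isolated)
Conditions: Dess–Martin periodinane, CH2Cl2, 0 °C → rt; then DBU (3 equiv), rt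
Reagents that add atoms: none
Why: Dess–Martin oxidation gives the deconjugated aldehyde and the amine base then moves the double bond into conjugation (prototropic isomerisation), so that every double-bond isomer from step 4 ends as one tetrasubstituted enal, the former ring CH stereocentre being erased on purpose.

Step 7
Reactants: 8 bromo-beta-cyclocitral; 9 methyl vinyl ketone
Product: 11 (1R,3S)-3-bromo-2,2-dimethyl-6-methylidene-1-[(2Z)-3-(trimethylsilyloxy)but-2-en-1-yl]cyclohexane-1-carbaldehyde, via (Z)-4-iodo-2-(trimethylsilyloxy)but-2-ene 10 (not isolated)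
Conditions: 9, Me3SiI, CH2Cl2, −78 → −40 °C; in a second flask 8, LiN(i-Pr)2, THF, −78 °C; then the solution of 10, DMPU, −78 → −40 °C; cold aq. NaHCO3 work-up, product used crude
Reagents that add atoms: iodotrimethylsilane, C[Si](C)(C)I
Why: Deconjugative alpha-alkylation of an enal, in which kinetic deprotonation of the methyl group cis to the formyl group gives the exocyclic lithium dienolate and this is alkylated at its alpha carbon (C6) by the allylic iodide 10 (from 1,4-addition of Me3SiI to 9) on the face anti to the C2 bromine, away from the axial C1 methyl group of the chair with equatorial bromine, which should set the quaternary centre, restore the C5 methylidene group and bring in the ketone already masked as its silyl enol ether.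

Step 8
Reactants: 11 silyl enol ether aldehyde; 12 (methoxymethyl)triphenylphosphonium chloride
Product: 14 2-[(1R,3S)-3-bromo-2,2-dimethyl-6-methylidene-1-(3-oxobutyl)cyclohexyl]acetaldehyde, via methyl enol ether 13 (not isolated)
Conditions: 12, NaN(SiMe3)2, THF, 0 °C; then 11, 0 °C → rt; then 1 M HCl, THF, 0 °C → rt; product used at once
Reagents that add atoms: water, O
Why: Wittig methoxymethylenation homologates the hindered, non-enolisable aldehyde by one carbon while the ketone stays masked as its silyl enol ether, and mild acid hydrolysis of both enol ethers then releases the aldehyde and the methyl ketone in one operation without touching a stereocentre.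

Step 9
Reactants: 14 keto aldehyde
Product: 15 (2R,3S,6R,8S)-8-bromo-3,7,7-trimethyl-11-methylidenespiro[5.5]undecane-2,3-diol
Conditions: SmI2 (2.5 equiv), t-BuOH (2 equiv), THF, −78 → −20 °C
Reagents that add atoms: none
Why: SmI2 transfers one electron to the aldehyde, the resulting ketyl adds to the samarium-bound ketone and a second electron gives the samarium diolate, which t-BuOH protonates (ketyl–carbonyl pinacol coupling; closest known type: SmI2-mediated cyclisation of keto aldehydes to cis-cyclohexane-1,2-diols). Ring B closes in the 6-exo-trig mode, the C8 ketyl carbon attacking the C9 carbonyl carbon and forming the C8–C9 bond. C8 and C9 should become cis because both oxygens are held on one trivalent samarium centre in the bond-forming transition state. The face is fixed by the chair of the forming ring, in which the bulky C1 is equatorial and C5 axial on the spiro carbon, the C9 methyl group is equatorial and the C8 oxygen is equatorial, away from the syn-axial C5; this puts both oxygens on the C1 face (8R,9S in target numbering). The step needs chemoselectivity for the two carbonyl groups over the secondary C2 bromide and the C5 methylidene group, which the absence of HMPA and the low temperature should secure, because alkyl bromides and unactivated alkenes react with SmI2 only under more forcing conditions. It also needs the aldehyde to be reduced before any aldol cyclisation of the keto aldehyde sets in, which the fast, cold and nearly neutral conditions favour.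

Step 10
Reactants: 15 cis diol
Product: 16 (2R,3S,6R,8S)-8-bromo-3,7,7-trimethyl-11-methylidenespiro[5.5]undecane-2,3-diyl sulfate (cyclic sulfate)
Conditions: NaH, THF, 0 °C; then 1,1'-sulfonyldiimidazole, −20 °C → rt
Reagents that add atoms: 1,1'-sulfonyldiimidazole, O=S(=O)(n1ccnc1)n1ccnc1
Why: Cyclic sulfate formation by double O-sulfonylation of the cis diol (secondary alkoxide first, ring closure by the tertiary alkoxide), chosen because it needs no oxidant that could attack the methylidene group, with both carbinol configurations retained.

Step 11
Reactants: 16 cyclic sulfate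
Product: 18 (2S,3S,6R,8S)-2,8-dibromo-3,7,7-trimethyl-11-methylidenespiro[5.5]undecan-3-ol, via lithium bromo sulfate 17 (not isolated)
Conditions: LiBr, THF, rt → 50 °C; then H2SO4 (cat.), H2O (2 equiv), THF, rt
Reagents that add atoms: lithium bromide, [Li+].[Br-]; water, O
Why: SN2 opening of the cyclic sulfate by bromide at the secondary carbon C8 with inversion (trans-diaxial product, bromine on the C5 face), followed by acid hydrolysis of the tertiary sulfate monoester, which keeps the C9 configuration whether the S–O bond or, through the bridged bromonium ion, the C9–O bond is cleaved.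

Step 12
Reactants: 18 trans-diaxial bromohydrin
Product: 19 (2S,6R,8S,9S)-2,8-dibromo-9-chloro-1,1,9-trimethyl-5-methylidenespiro[5.5]undecane
Conditions: SOCl2, 2,6-lutidine, CH2Cl2, −40 → 0 °C
Reagents that add atoms: thionyl chloride, O=S(Cl)Cl
Why: Deoxychlorination with neighbouring-group participation, in which the tertiary chlorosulfite ionises with help from the antiperiplanar C8 bromine to the bromonium ion on the C5 face and chloride enters C9 from the C1 face, so that C9 keeps its configuration under buffered conditions that spare the methylidene group (should bromide have entered at C9 in step 11, the regioisomeric bromohydrin would give 20 directly by the same retentive substitution).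

Step 13
Reactants: 19 trans-diaxial bromochloride
Product: 20 (2S,6R,8R,9R)-2,9-dibromo-8-chloro-1,1,9-trimethyl-5-methylidenespiro[5.5]undecane
Conditions: MeCN, K2CO3 (suspended, acid scavenger), 70 °C
Reagents that add atoms: none
Why: Thermal diaxial-to-diequatorial rearrangement of a vicinal dihalide (1,2-interchange through a bromonium chloride ion pair), in which bromine moves from C8 to C9 on the C5 face and chlorine from C9 to C8 on the C1 face, inverting both carbons to the trans-diequatorial target, the expected driving force being loss of the syn-axial contact between the C8 bromine and C5.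

Compound list
1 | geranyl acetate | CC(C)=CCC/C(C)=C/COC(C)=O | starting material
2 | (2E)-5-[(2R)-3,3-dimethyloxiran-2-yl]-3-methylpent-2-en-1-yl acetate | CC1(C)O[C@@H]1CC/C(C)=C/COC(C)=O | intermediate
3 | (2E,6S)-6-bromo-7-hydroxy-3,7-dimethyloct-2-en-1-yl acetate | CC(=O)OC/C=C(\C)CC[C@H](Br)C(C)(C)O | intermediate
4 | (2E,6S)-6-bromo-7-chloro-3,7-dimethyloct-2-en-1-yl acetate | CC(=O)OC/C=C(\C)CC[C@H](Br)C(C)(C)Cl | intermediate
5 | [(1R,3S)-3-bromo-2,2-dimethyl-6-methylidenecyclohexyl]methyl acetate | C=C1CC[C@H](Br)C(C)(C)[C@@H]1COC(C)=O | intermediate
6 | [(1R,3S)-3-bromo-2,2-dimethyl-6-methylidenecyclohexyl]methanol | C=C1CC[C@H](Br)C(C)(C)[C@@H]1CO | intermediate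
7 | (1R,3S)-3-bromo-2,2-dimethyl-6-methylidenecyclohexane-1-carbaldehyde (bromo-gamma-cyclocitral) | C=C1CC[C@H](Br)C(C)(C)[C@@H]1C=O | intermediate
8 | (5S)-5-bromo-2,6,6-trimethylcyclohex-1-ene-1-carbaldehyde (bromo-beta-cyclocitral) | CC1=C(C=O)C(C)(C)[C@@H](Br)CC1 | intermediate
9 | methyl vinyl ketone | C=CC(C)=O | starting material
10 | (Z)-4-iodo-2-(trimethylsilyloxy)but-2-ene | C/C(O[Si](C)(C)C)=C/CI | intermediate
11 | (1R,3S)-3-bromo-2,2-dimethyl-6-methylidene-1-[(2Z)-3-(trimethylsilyloxy)but-2-en-1-yl]cyclohexane-1-carbaldehyde | C=C1CC[C@H](Br)C(C)(C)[C@]1(C/C=C(/C)O[Si](C)(C)C)C=O | intermediate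
12 | (methoxymethyl)triphenylphosphonium chloride | COC[P+](c1ccccc1)(c1ccccc1)c1ccccc1.[Cl-] | starting material
13 | [(2Z)-4-[(1R,3S)-3-bromo-1-(2-methoxyethenyl)-2,2-dimethyl-6-methylidenecyclohexyl]but-2-en-2-yl]oxy(trimethyl)silane, E/Z mixture at the methoxyethenyl group | C=C1CC[C@H](Br)C(C)(C)[C@]1(C/C=C(/C)O[Si](C)(C)C)C=COC | intermediate
14 | 2-[(1R,3S)-3-bromo-2,2-dimethyl-6-methylidene-1-(3-oxobutyl)cyclohexyl]acetaldehyde | C=C1CC[C@H](Br)C(C)(C)[C@]1(CCC(C)=O)CC=O | intermediate
15 | (2R,3S,6R,8S)-8-bromo-3,7,7-trimethyl-11-methylidenespiro[5.5]undecane-2,3-diol | C=C1CC[C@H](Br)C(C)(C)[C@@]12CC[C@@](O)(C)[C@H](O)C2 | intermediate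
16 | (2R,3S,6R,8S)-8-bromo-3,7,7-trimethyl-11-methylidenespiro[5.5]undecane-2,3-diyl sulfate (cyclic sulfate) | C=C1CC[C@H](Br)C(C)(C)[C@@]12CC[C@]3(C)OS(=O)(=O)O[C@@H]3C2 | intermediate
17 | lithium (2S,3S,6R,8S)-2,8-dibromo-3,7,7-trimethyl-11-methylidenespiro[5.5]undecan-3-yl sulfate | C=C1CC[C@H](Br)C(C)(C)[C@@]12CC[C@@](OS(=O)(=O)[O-])(C)[C@@H](Br)C2.[Li+] | intermediate
18 | (2S,3S,6R,8S)-2,8-dibromo-3,7,7-trimethyl-11-methylidenespiro[5.5]undecan-3-ol | C=C1CC[C@H](Br)C(C)(C)[C@@]12CC[C@@](O)(C)[C@@H](Br)C2 | intermediate
19 | (2S,6R,8S,9S)-2,8-dibromo-9-chloro-1,1,9-trimethyl-5-methylidenespiro[5.5]undecane | C=C1CC[C@H](Br)C(C)(C)[C@@]12CC[C@@](Cl)(C)[C@@H](Br)C2 | intermediate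
20 | (2S,6R,8R,9R)-2,9-dibromo-8-chloro-1,1,9-trimethyl-5-methylidenespiro[5.5]undecane | C=C1CC[C@H](Br)C(C)(C)[C@@]12CC[C@@](C)(Br)[C@H](Cl)C2 | target

Total step count: 13. Longest linear sequence: 13 steps (1 → 20); 9 and 12 enter as commercial materials, and 10 is made in the flask within step 7.

Steps most likely to fail

Step 7. Several processes may compete with the intended alkylation:
- deprotonation at the ring CH2 group instead of the methyl group, which leads into the endocyclic alkene series;
- O-alkylation or silyl transfer to the dienolate;
- attack of the dienolate carbon on the C2–Br carbon, closing a cyclopropane;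
- poor facial selectivity at C6.

The fallback sets out from bromo-gamma-cyclocitral 7, obtained from step 6 by leaving out DBU and freed from ring-alkene isomers on AgNO3-impregnated silica. Conjugate addition of 7 to acrylonitrile with catalytic DBU in MeCN at 0 °C removes only the acidic alpha hydrogen, and the small stationary amount of dienolate is trapped at once; this should give the cyanoethyl aldehyde F1. Methoxymethylenation with Ph3P=CHOMe in THF should give the enol ether nitrile F2. MeLi in Et2O (−78 → 0 °C) adds to the nitrile, and aqueous HCl then hydrolyses the imine and the enol ether, which returns the route to 14.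

Step 11. Bromide has to reach C8 past the syn-axial C5 methylidene carbon, so slow substitution, elimination of the sulfate or competing ionisation at C9 may take over. The fallback sets out from diol 15 and delivers bromide by trans-diaxial opening of an epoxide instead. 2-Acetoxy-2-methylpropanoyl bromide in MeCN converts the cis diol through its acetoxonium ion into the trans bromo acetate F3, with bromide entering at the tertiary carbon on the C5 face. K2CO3 in MeOH removes the acetyl group, and the alkoxide displaces the bromide to give the C1-face epoxide F4. Li2NiBr4 in THF should open F4 at the secondary carbon C8 from the C5 face, which returns the route to 18.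

Step 9. The coupling may give the trans diol or the cis diol on the wrong face; simple reduction of the aldehyde, aldol cyclisation of the keto aldehyde or reductive loss of the C2 bromide may also intervene. The fallback sets out from 14 and closes ring B by olefin metathesis, adding the oxygens afterwards. Double methylenation with Ph3P=CH2 in THF should give the triene F5. Ring-closing metathesis with the second-generation Grubbs catalyst RuCl2(=CHPh)(H2IMes)(PCy3) in CH2Cl2 should give the ring-B cyclohexene F6; the methylidene group, flanked by two quaternary carbons, should stay out. Dihydroxylation with catalytic OsO4 and N-methylmorpholine N-oxide should take place at the more electron-rich trisubstituted alkene, from the face opposite the pseudo-axial C5, which returns the route to 15.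

Further compounds
F1 | step 7 | 3-[(1R,3S)-3-bromo-1-formyl-2,2-dimethyl-6-methylidenecyclohexyl]propanenitrile | C=C1CC[C@H](Br)C(C)(C)[C@]1(CCC#N)C=O
F2 | step 7 | 3-[(1R,3S)-3-bromo-1-(2-methoxyethenyl)-2,2-dimethyl-6-methylidenecyclohexyl]propanenitrile, E/Z mixture | C=C1CC[C@H](Br)C(C)(C)[C@]1(CCC#N)C=COC
F3 | step 11 | (2R,3R,6R,8S)-3,8-dibromo-3,7,7-trimethyl-11-methylidenespiro[5.5]undecan-2-yl acetate | C=C1CC[C@H](Br)C(C)(C)[C@@]12CC[C@@](C)(Br)[C@H](OC(C)=O)C2
F4 | step 11 | (2R,3S,6R,8S)-8-bromo-2,3-epoxy-3,7,7-trimethyl-11-methylidenespiro[5.5]undecane | C=C1CC[C@H](Br)C(C)(C)[C@@]12CC[C@]3(C)O[C@@H]3C2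
F5 | step 9 | (1R,3S)-3-bromo-2,2-dimethyl-1-(3-methylbut-3-en-1-yl)-6-methylidene-1-(prop-2-en-1-yl)cyclohexane | C=C1CC[C@H](Br)C(C)(C)[C@]1(CCC(C)=C)CC=C
F6 | step 9 | (6R,8S)-8-bromo-3,7,7-trimethyl-11-methylidenespiro[5.5]undec-2-ene | C=C1CC[C@H](Br)C(C)(C)[C@@]12CCC(C)=CC2
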